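**Retrosynthetic overview**
- Target: (3S,5S,6S,3'R,6'R)-5,6-dihydro-β,ε-carotene-3,5,6,3'-tetrol; the last step is fluoride removal of four silyl ethers.
- The strategy rests on the trisubstituted E alkene C9'(CH3)=C10' next to the cyclohexene ring C1'–C6'. It is read as terminal alkyne C9'≡C10' + methyl + alkenyl carbon C11': methylalumination of a C13 enyne, then Zn/Pd coupling with a C26 heptaenyl 11'-iodide, makes C9'–CH3 and C10'–C11'.
- Enyne: (R)-α-ionone → ketal → allylic oxidation at C3' → trans-selective reduction → TBS ether → ketone → terminal alkyne.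
- Iodide: ketoisophorone → (4R,6R)-actinol → Rubottom hydroxylation (C5) → axial acetylide addition (C6) → Red-Al → C15 phosphonium + C10 dialdehyde → C25 aldehyde → Takai iodoolefination.
- No ring is closed: both six-membered rings are carried in from α-ionone and ketoisophorone.

Key step: step 19

Assumption: carotenoid numbering is used (C1–C6 triol ring, C1'–C6' cyclohexene ring); α-ionone is bought as the racemate and its (R) enantiomer is taken by chromatography on a chiral phase, counted as step 1.

**Fragment A: cyclohexene-ring C13 enyne**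

Step 1
Reactants: 1 (±)-α-ionone
Product: 2 (R)-(+)-α-ionone
Conditions: preparative SFC, cellulose tris(3,5-dimethylphenylcarbamate) phase, CO2/i-PrOH, 35 °C
Reagents that add atoms: none
Why: Chromatographic resolution; the enantiomers differ only at C6' and should separate on a carbamate-derivatised polysaccharide phase, and the dextrorotatory (R) enantiomer keeps its configuration because no acid or base is present.

Step 2
Reactants: 2 (R)-α-ionone
Product: 3 (R)-α-ionone ethylene ketal
Conditions: TMSOCH2CH2OTMS, TMSOTf (2 mol %), CH2Cl2, −78 → −20 °C; pyridine quench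
Reagents that add atoms: 1,2-bis(trimethylsilyloxy)ethane, C[Si](C)(C)OCCO[Si](C)(C)C
Why: Noyori ketalisation under aprotic low-temperature conditions masks the C9' ketone without the alkene migration that protic acid can cause, so C6' is untouched.

Step 3
Reactants: 3 ketal
Product: 4 3'-oxo ketal (4R)
Conditions: t-BuOOH (70% aq., 5 equiv), Rh2(cap)4 (1 mol %), K2CO3, CH2Cl2, rt
Reagents that add atoms: tert-butyl hydroperoxide, CC(C)(C)OO
Why: Radical allylic oxidation (tert-butylperoxy chain) should take the only accessible allylic methylene, C3', because the doubly allylic C6'–H is shielded by the gem-dimethyl group, the C5' methyl and the side chain; the ketal is stable to the basic medium.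

Step 4
Reactants: 4 3'-oxo ketal
Product: 5 trans allylic alcohol (1R,4R)
Conditions: L-Selectride (LiBH(s-Bu)3, 1.2 equiv), THF, −78 °C; then H2O
Reagents that add atoms: none
Why: 1,2-Reduction of a β,β-disubstituted cyclohexenone by a bulky borohydride; the hydride should enter anti to the axial C1' methyl of the sofa conformer with the side chain pseudoaxial, placing the new hydroxyl trans to the side chain (3'R), and any cis epimer is removed by chromatography.

Step 5
Reactants: 5 trans allylic alcohol
Product: 6 TBS ether of the ketal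
Conditions: TBSCl, imidazole, DMF, rt
Reagents that add atoms: tert-butyldimethylsilyl chloride, CC(C)(C)[Si](C)(C)Cl
Why: Standard silylation of a secondary alcohol under conditions that leave the ketal intact.

Step 6
Reactants: 6 TBS ether of the ketal
Product: 7 (3R,6R)-3-(tert-butyldimethylsilyloxy)-α-ionone
Conditions: PPTS (cat.), acetone/H2O, rt
Reagents that add atoms: water, O
Why: Mild acid-catalysed ketal hydrolysis; the allylic dioxolane should cleave much faster than the secondary silyl ether.

Step 7
Reactants: 7 silyloxy-α-ionone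
Product: 11 cyclohexene-ring C13 enyne, via lithium enolate 8 (not isolated), via dienyl phosphate 9 (not isolated), via lithium acetylide 10 (not isolated)
Conditions: LDA (1.1 equiv), THF, −78 °C; ClP(O)(OEt)2, −78 °C → rt; LDA (2.3 equiv), −78 °C → rt; then H2O
Reagents that add atoms: none
Why: Kinetic enolisation of the methyl ketone on the methyl side, O-phosphorylation and base-induced elimination of diethyl phosphate (enol phosphate to alkyne conversion) turn the acetyl group into C9'≡C10'H; low temperature keeps the hindered C6'–H untouched.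

**Fragment B: triol-ring C26 iodide**

Step 8
Reactants: 12 ketoisophorone
Product: 13 (6R)-levodione
Conditions: ene-reductase OYE2, NADP+ (cat.), D-glucose, glucose dehydrogenase, phosphate buffer pH 6.5, 30 °C
Reagents that add atoms: none
Why: Enzymatic conjugate reduction of the enedione C=C; the flavin delivers hydride to one face and sets the methyl-bearing centre as R, and prompt extraction limits epimerisation.

Step 9
Reactants: 13 (6R)-levodione
Product: 14 (4R,6R)-actinol
Conditions: L-Selectride (1.05 equiv), THF, −78 °C; then H2O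
Reagents that add atoms: none
Why: The bulky hydride should reduce only the unhindered C4 carbonyl, attacking from the equatorial side anti to the axial C2 methyl, which gives the axial alcohol trans to the equatorial C6 methyl (4R); this centre becomes C3 of the target.

Step 10
Reactants: 14 actinol
Product: 15 actinol TBS ether
Conditions: TBSCl, imidazole, DMF, rt → 40 °C
Reagents that add atoms: tert-butyldimethylsilyl chloride, CC(C)(C)[Si](C)(C)Cl
Why: Standard silylation of the secondary alcohol; the ketone is too hindered to interfere.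

Step 11
Reactants: 15 actinol TBS ether
Product: 16 trimethylsilyl enol ether
Conditions: TMSOTf, Et3N, CH2Cl2, 0 °C → rt
Reagents that add atoms: trimethylsilyl triflate, C[Si](C)(C)OS(=O)(=O)C(F)(F)F
Why: Soft enolisation; only one α-carbon carries hydrogen, so a single enol ether forms, and the methyl-bearing stereocentre is given up on purpose.

Step 12
Reactants: 16 silyl enol ether
Product: 19 ketol (2S,4S), via silyloxy epoxide 17 (not isolated), via α-silyloxy ketone 18 (not isolated)
Conditions: mCPBA, NaHCO3, hexane/CH2Cl2, −20 → 0 °C; then citric acid, MeOH, rt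
Reagents that add atoms: 3-chloroperbenzoic acid, OOC(=O)c1cccc(Cl)c1
Why: Rubottom oxidation; in the half-chair with the silyloxy group equatorial, the pseudoaxial methyl of the gem-dimethyl carbon blocks the face anti to that group, so the peracid should add syn to it and give the C5 hydroxyl cis to the C3 oxygen (5S) after silyl shift and methanolysis.

Step 13
Reactants: 19 ketol; 20 (E)-3-methylpent-2-en-4-yn-1-ol
Product: 22 C15 enynetriol (1R,2S,4S), via dilithio enynolate 21 (not isolated)
Conditions: 20 (3 equiv), n-BuLi (6 equiv), THF, −78 → 0 °C; add 19, −78 °C → rt; then H2O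
Reagents that add atoms: none
Why: 1,2-Addition of a lithium acetylide to the ketone; in the chair with the C3 and C5 oxygens equatorial, the axial methyls at C1 and C5 block the equatorial path, so the slim nucleophile should attack axially, trans to the C5 methyl, giving the chain cis to the C5 oxygen and the C6 hydroxyl trans to it.

Step 14
Reactants: 22 C15 enynetriol
Product: 23 C15 dienetriol (1S,2S,4S)
Conditions: Red-Al (NaAlH2(OCH2CH2OMe)2), THF, 0 °C → rt; then aq. NaOH
Reagents that add atoms: none
Why: Alkoxide-directed trans-hydroalumination of the tertiary propargylic alcohol and protonolysis give the E C7=C8 alkene; C6 is unchanged in space, and its descriptor changes only through the priority rules.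

Step 15
Reactants: 23 C15 dienetriol
Product: 25 C15 phosphonium bromide, via allylic bromide 24 (not isolated)
Conditions: CBr4 (1.2 equiv), PPh3 (2.5 equiv), CH2Cl2, −20 °C → rt
Reagents that add atoms: triphenylphosphine, c1ccccc1P(c1ccccc1)c1ccccc1; carbon tetrabromide, BrC(Br)(Br)Br
Why: Appel bromination of the primary allylic alcohol followed by quaternisation with the excess phosphine; the two tertiary hydroxyls are too hindered to react and no strong acid is set free.

Step 16
Reactants: 25 C15 phosphonium bromide; 26 (2E,4E,6E)-2,7-dimethylocta-2,4,6-trienedial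
Product: 28 C25 aldehyde with free 5,6-diol, via phosphorus ylide 27 (not isolated)
Conditions: 26 (3 equiv), NaOMe, MeOH/CH2Cl2, 0 °C → rt; then heptane, 90 °C, dark
Reagents that add atoms: none
Why: Wittig olefination forms C11=C12; excess dialdehyde favours monocondensation, the ylide tolerates the free tertiary hydroxyls, and heating should equilibrate the hindered 11Z isomer to the all-E aldehyde.

Step 17
Reactants: 28 C25 aldehyde
Product: 29 bis(trimethylsilyl) C25 aldehyde
Conditions: N-(trimethylsilyl)imidazole, CH2Cl2, rt → 40 °C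
Reagents that add atoms: N-(trimethylsilyl)imidazole, C[Si](C)(C)n1ccnc1
Why: This neutral, powerful silyl donor should cap both hindered tertiary hydroxyls without touching the polyenal.

Step 18
Reactants: 29 bis(trimethylsilyl) C25 aldehyde
Product: 30 triol-ring C26 heptaenyl 11'-iodide
Conditions: CrCl2 (8 equiv), CHI3 (3 equiv), THF/1,4-dioxane, 0 °C → rt, dark
Reagents that add atoms: iodoform, IC(I)I
Why: Takai olefination; the geminal dichromium reagent adds to the aldehyde and anti elimination should give the E iodoalkene C11'=C12', with silyl ethers tolerated.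

**Coupling and deprotection**

Step 19
Reactants: 11 cyclohexene-ring C13 enyne; 31 trimethylaluminium; 30 C26 heptaenyl iodide
Product: 34 fully silylated carotenoid, via alkenylalane 32 (not isolated), via alkenylzinc chloride 33 (not isolated)
Conditions: 11 (1.3 equiv), Me3Al (2.6 equiv), Cp2ZrCl2 (0.25 equiv), CH2Cl2, 0 °C → rt; evaporate; THF, ZnCl2 (1.3 equiv), 0 °C; 30 (1.0 equiv), Pd(PPh3)4 (5 mol %, zerovalent palladium), rt, dark
Reagents that add atoms: none
Why: Me3Al and Cp2ZrCl2 form a methylzirconocene–aluminium species that adds syn across the terminal alkyne of 11, methyl to the internal carbon C9' and metal to the terminal carbon C10', and transfer to aluminium gives the (E)-alkenylalane 32. ZnCl2 converts 32 into alkenylzinc 33, which enters the palladium cycle (oxidative addition of the C11'–I bond of 30 to zerovalent palladium, zinc-to-palladium transmetalation, reductive elimination) and forms C10'–C11' with retention at both alkene carbons. The closest known reaction type is zirconium-catalysed methylalumination of terminal alkynes and conjugated enynes followed by Negishi alkenyl–alkenyl coupling. No ring is closed and no stereocentre is made; the C9'=C10' geometry comes from the syn addition and the C11'=C12' geometry from the iodide. The step needs regio- and syn-selective methyl delivery, which the terminal alkyne secures because its unsubstituted carbon takes the metal, and it needs C6' to stay intact, which should hold because the alkyne has no propargylic hydrogen and C6' is insulated by the C7'=C8' alkene. The silyl ethers of both partners carry no acidic hydrogen and are not expected to react with Me3Al at room temperature.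

Step 20
Reactants: 34 fully silylated carotenoid
Product: 35 target tetrol
Conditions: TBAF (6 equiv), THF, 0 °C → rt, dark
Reagents that add atoms: none
Why: Fluoride cleaves all four Si–O bonds under non-acidic conditions, which spares the allylic C3' hydroxyl, the tertiary allylic C6 hydroxyl and the polyene.

**Compound list**

1 | (±)-α-ionone, (E)-4-(2,6,6-trimethylcyclohex-2-en-1-yl)but-3-en-2-one, racemic | CC1=CCCC(C)(C)C1/C=C/C(C)=O | starting material
2 | (R)-(+)-α-ionone | CC1=CCCC(C)(C)[C@H]1/C=C/C(C)=O | intermediate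
3 | 2-methyl-2-[(E)-2-[(1R)-2,6,6-trimethylcyclohex-2-en-1-yl]ethenyl]-1,3-dioxolane | CC1=CCCC(C)(C)[C@H]1/C=C/C2(C)OCCO2 | intermediate
4 | (4R)-3,5,5-trimethyl-4-[(E)-2-(2-methyl-1,3-dioxolan-2-yl)ethenyl]cyclohex-2-en-1-one | CC1=CC(=O)CC(C)(C)[C@H]1/C=C/C2(C)OCCO2 | intermediate
5 | (1R,4R)-3,5,5-trimethyl-4-[(E)-2-(2-methyl-1,3-dioxolan-2-yl)ethenyl]cyclohex-2-en-1-ol (hydroxyl trans to side chain) | CC1=C[C@H](O)CC(C)(C)[C@H]1/C=C/C2(C)OCCO2 | intermediate
6 | tert-butyldimethylsilyl ether of 5 | CC1=C[C@H](O[Si](C)(C)C(C)(C)C)CC(C)(C)[C@H]1/C=C/C2(C)OCCO2 | intermediate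
7 | (E)-4-[(1R,4R)-4-(tert-butyldimethylsilyloxy)-2,6,6-trimethylcyclohex-2-en-1-yl]but-3-en-2-one | CC1=C[C@H](O[Si](C)(C)C(C)(C)C)CC(C)(C)[C@H]1/C=C/C(C)=O | intermediate
8 | lithium enolate of 7 on the methyl side | CC1=C[C@H](O[Si](C)(C)C(C)(C)C)CC(C)(C)[C@H]1/C=C/C(=C)O[Li] | intermediate
9 | diethyl dienyl phosphate of 7 | CC1=C[C@H](O[Si](C)(C)C(C)(C)C)CC(C)(C)[C@H]1/C=C/C(=C)OP(=O)(OCC)OCC | intermediate
10 | lithium acetylide of 11 | CC1=C[C@H](O[Si](C)(C)C(C)(C)C)CC(C)(C)[C@H]1/C=C/C#C[Li] | intermediate
11 | cyclohexene-ring C13 enyne, [(1R,4R)-4-[(E)-but-1-en-3-ynyl]-3,5,5-trimethylcyclohex-2-en-1-yl]oxy-tert-butyldimethylsilane | CC1=C[C@H](O[Si](C)(C)C(C)(C)C)CC(C)(C)[C@H]1/C=C/C#C | intermediate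
12 | ketoisophorone, 2,6,6-trimethylcyclohex-2-ene-1,4-dione | CC1=CC(=O)CC(C)(C)C1=O | starting material
13 | (6R)-levodione, (R)-2,2,6-trimethylcyclohexane-1,4-dione | C[C@@H]1CC(=O)CC(C)(C)C1=O | intermediate
14 | (4R,6R)-actinol, (4R,6R)-4-hydroxy-2,2,6-trimethylcyclohexanone | C[C@@H]1C[C@@H](O)CC(C)(C)C1=O | intermediate
15 | (4R,6R)-4-(tert-butyldimethylsilyloxy)-2,2,6-trimethylcyclohexanone | C[C@@H]1C[C@@H](O[Si](C)(C)C(C)(C)C)CC(C)(C)C1=O | intermediate
16 | (4R)-4-(tert-butyldimethylsilyloxy)-2,6,6-trimethyl-1-(trimethylsilyloxy)cyclohex-1-ene | CC1=C(O[Si](C)(C)C)C(C)(C)C[C@H](O[Si](C)(C)C(C)(C)C)C1 | intermediate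
17 | silyloxy epoxide of 16, epoxide oxygen cis to the silyloxy group | C[C@@]12O[C@]1(O[Si](C)(C)C)C(C)(C)C[C@H](O[Si](C)(C)C(C)(C)C)C2 | intermediate
18 | (2S,4S)-4-(tert-butyldimethylsilyloxy)-2,6,6-trimethyl-2-(trimethylsilyloxy)cyclohexanone | O=C1C(C)(C)C[C@H](O[Si](C)(C)C(C)(C)C)C[C@]1(C)O[Si](C)(C)C | intermediate
19 | (2S,4S)-4-(tert-butyldimethylsilyloxy)-2-hydroxy-2,6,6-trimethylcyclohexanone | O=C1C(C)(C)C[C@H](O[Si](C)(C)C(C)(C)C)C[C@]1(C)O | intermediate
20 | (E)-3-methylpent-2-en-4-yn-1-ol | C#C/C(C)=C/CO | starting material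
21 | dilithio derivative of 20 (alkoxide and acetylide) | [Li]C#C/C(C)=C/CO[Li] | intermediate
22 | (1R,2S,4S)-4-(tert-butyldimethylsilyloxy)-1-[(E)-5-hydroxy-3-methylpent-3-en-1-ynyl]-2,6,6-trimethylcyclohexane-1,2-diol | OC/C=C(C)/C#C[C@]1(O)C(C)(C)C[C@H](O[Si](C)(C)C(C)(C)C)C[C@]1(C)O | intermediate
23 | (1S,2S,4S)-4-(tert-butyldimethylsilyloxy)-1-[(1E,3E)-5-hydroxy-3-methylpenta-1,3-dienyl]-2,6,6-trimethylcyclohexane-1,2-diol | OC/C=C(C)/C=C/[C@]1(O)C(C)(C)C[C@H](O[Si](C)(C)C(C)(C)C)C[C@]1(C)O | intermediate
24 | primary allylic bromide of 23 | BrC/C=C(C)/C=C/[C@]1(O)C(C)(C)C[C@H](O[Si](C)(C)C(C)(C)C)C[C@]1(C)O | intermediate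
25 | triphenylphosphonium bromide of 23 at C11 | [Br-].c1ccccc1[P+](c1ccccc1)(c1ccccc1)C/C=C(C)/C=C/[C@]2(O)C(C)(C)C[C@H](O[Si](C)(C)C(C)(C)C)C[C@]2(C)O | intermediate
26 | (2E,4E,6E)-2,7-dimethylocta-2,4,6-trienedial | O=C/C(C)=C/C=C/C=C(C)/C=O | starting material
27 | phosphorus ylide of 25 | c1ccccc1P(c1ccccc1)(c1ccccc1)=C/C=C(C)/C=C/[C@]2(O)C(C)(C)C[C@H](O[Si](C)(C)C(C)(C)C)C[C@]2(C)O | intermediate
28 | (3S,5S,6S)-3-(tert-butyldimethylsilyloxy)-5,6-dihydroxy-5,6-dihydro-12'-apo-β-caroten-12'-al, all-E | O=C/C(C)=C/C=C/C=C(C)/C=C/C=C(C)/C=C/[C@]1(O)C(C)(C)C[C@H](O[Si](C)(C)C(C)(C)C)C[C@]1(C)O | intermediate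
29 | 5,6-bis(trimethylsilyl) ether of 28 | O=C/C(C)=C/C=C/C=C(C)/C=C/C=C(C)/C=C/[C@]1(O[Si](C)(C)C)C(C)(C)C[C@H](O[Si](C)(C)C(C)(C)C)C[C@]1(C)O[Si](C)(C)C | intermediate
30 | triol-ring C26 heptaenyl 11'-iodide, all-E, 3-OTBS, 5,6-bis-OTMS | I/C=C/C(C)=C/C=C/C=C(C)/C=C/C=C(C)/C=C/[C@]1(O[Si](C)(C)C)C(C)(C)C[C@H](O[Si](C)(C)C(C)(C)C)C[C@]1(C)O[Si](C)(C)C | intermediate
31 | trimethylaluminium | C[Al](C)C | starting material
32 | (E)-alkenyl dimethylalane from 11, methyl at C9', aluminium at C10' | CC1=C[C@H](O[Si](C)(C)C(C)(C)C)CC(C)(C)[C@H]1/C=C/C(C)=C/[Al](C)C | intermediate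
33 | (E)-alkenylzinc chloride from 32 | CC1=C[C@H](O[Si](C)(C)C(C)(C)C)CC(C)(C)[C@H]1/C=C/C(C)=C/[Zn]Cl | intermediate
34 | fully silylated target (3,3'-bis-OTBS, 5,6-bis-OTMS) | CC1=C[C@H](O[Si](C)(C)C(C)(C)C)CC(C)(C)[C@H]1/C=C/C(C)=C/C=C/C(C)=C/C=C/C=C(C)/C=C/C=C(C)/C=C/[C@]1(O[Si](C)(C)C)C(C)(C)C[C@H](O[Si](C)(C)C(C)(C)C)C[C@]1(C)O[Si](C)(C)C | intermediate
35 | (3S,5S,6S,3'R,6'R)-5,6-dihydro-β,ε-carotene-3,5,6,3'-tetrol | CC1=C[C@H](O)CC(C)(C)[C@H]1/C=C/C(C)=C/C=C/C(C)=C/C=C/C=C(C)/C=C/C=C(C)/C=C/[C@]1(O)C(C)(C)C[C@H](O)C[C@]1(C)O | target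

**Step count and risks**

Total step count: 20. Longest linear sequence: 13 steps (steps 8–20, ketoisophorone to target).

Steps most likely to fail:

1. Step 19. The light-sensitive heptaenyl iodide may decay or scramble its alkene geometry before it couples, the alkenylmetal may be lost to protonolysis or homocoupling, or the tertiary trimethylsilyl ethers may be cleaved by the aluminium Lewis acids. Fallback: form C11'=C12' by Wittig olefination instead, setting out from ketone 7 and aldehyde 29. Vinylmagnesium bromide (THF, −78 °C) adds 1,2 to 7 to give the tertiary vinyl carbinol F1. PPh3·HBr (CH2Cl2, 0 °C) converts it with allylic transposition into the cyclohexene-ring C15 phosphonium bromide F2. NaHMDS (THF, −78 °C) gives the ylide F3, which condenses with 29; thermal equilibration of the hindered 11'Z isomer should then give 34, where the route is rejoined.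

2. Step 12. The peracid oxygen may be delivered to the face anti to the 3-silyloxy group, or facial discrimination may be poor, which would give the 5-epimeric ketol. Fallback: install the C5 oxygen after the chain by epoxide opening, setting out from 15. KHMDS and PhNTf2 (THF, −78 °C) give the enol triflate F4. Sonogashira coupling with 20 (PdCl2(PPh3)2, CuI, i-Pr2NH) gives the ring dienynol F5. mCPBA/NaHCO3 epoxidises the tetrasubstituted ring alkene with the same facial bias, giving the 5,6-epoxide anti to the silyloxy group F6. Dilute HClO4 in THF/water should open it at C5 with inversion, because the alkynyl group disfavours ionisation at C6; this places the C5 hydroxyl cis to the C3 oxygen and trans to the C6 hydroxyl and rejoins the route at 22.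

3. Step 4. The hydride may enter from the other face of the ring enone (poor or reversed facial selectivity), giving mainly the cis alcohol. Fallback: correct C3' by inversion, setting out from 4. The same reduction then delivers the cis alcohol F7. Mitsunobu esterification (4-nitrobenzoic acid, PPh3, DIAD, THF, 0 °C) inverts C3' and gives the trans 4-nitrobenzoate F8. K2CO3 in MeOH releases 5, where the route is rejoined.

**Further compounds**

F1 | step 19 | (E)-1-[(1R,4R)-4-(tert-butyldimethylsilyloxy)-2,6,6-trimethylcyclohex-2-en-1-yl]-3-methylpenta-1,4-dien-3-ol (carbinol epimers) | CC1=C[C@H](O[Si](C)(C)C(C)(C)C)CC(C)(C)[C@H]1/C=C/C(C)(O)C=C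
F2 | step 19 | cyclohexene-ring C15 dienyl triphenylphosphonium bromide | [Br-].CC1=C[C@H](O[Si](C)(C)C(C)(C)C)CC(C)(C)[C@H]1/C=C/C(C)=C/C[P+](c2ccccc2)(c2ccccc2)c2ccccc2
F3 | step 19 | phosphorus ylide of F2 | CC1=C[C@H](O[Si](C)(C)C(C)(C)C)CC(C)(C)[C@H]1/C=C/C(C)=C/C=P(c2ccccc2)(c2ccccc2)c2ccccc2
F4 | step 12 | (4R)-4-(tert-butyldimethylsilyloxy)-2,6,6-trimethylcyclohex-1-enyl triflate | CC1=C(OS(=O)(=O)C(F)(F)F)C(C)(C)C[C@H](O[Si](C)(C)C(C)(C)C)C1
F5 | step 12 | (E)-5-[(4R)-4-(tert-butyldimethylsilyloxy)-2,6,6-trimethylcyclohex-1-enyl]-3-methylpent-2-en-4-yn-1-ol | CC1=C(C#C/C(C)=C/CO)C(C)(C)C[C@H](O[Si](C)(C)C(C)(C)C)C1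
F6 | step 12 | 5,6-epoxide of F5, epoxide oxygen trans to the silyloxy group | C[C@]12O[C@@]1(C#C/C(C)=C/CO)C(C)(C)C[C@H](O[Si](C)(C)C(C)(C)C)C2
F7 | step 4 | (1S,4R)-3,5,5-trimethyl-4-[(E)-2-(2-methyl-1,3-dioxolan-2-yl)ethenyl]cyclohex-2-en-1-ol (cis alcohol) | CC1=C[C@@H](O)CC(C)(C)[C@H]1/C=C/C2(C)OCCO2
F8 | step 4 | (1R,4R) 4-nitrobenzoate of 5 | CC1=C[C@H](OC(=O)c2ccc(cc2)[N+](=O)[O-])CC(C)(C)[C@H]1/C=C/C3(C)OCCO3
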